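(The runs were generated by integration on assumed constants, and the scatter is random.)

Larch, with twice the X of cedar, holds 12.8 % of E at 40.0 h, more than cedar's 7.0 %.

| flask | L | X | remark | time |
|---|---|---|---|---|
| cedar | 23 mM | 2 mol% | run made earlier |  |
| alder | 52 mM | 2 mol% | run made earlier |  |
| larch | 35 mM | 4 mol% | run made earlier |  |
| winter | 35 mM | 2 mol% |  | 2.5 d |
| dusk | 35 mM | 2 mol% |  | 5.0 d |
| noon | 35 mM | 2 mol% |  | 10 d |

| run | time / h | Z / % | E / % | J / % | L / % |
|---|---|---|---|---|---|
| cedar | 10.0 | 1.7 | 1.1 | 2.7 | 62.9 |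
| cedar | 20.0 | 7.4 | 1.7 | 0 | 42.4 |
| cedar | 25.0 | 5.5 | 3.4 | 2.2 | 35.6 |
| cedar | 40.0 | 7.8 | 7.0 | 1.0 | 26.2 |
| alder | 5.00 | 3.2 | 0 | 2.1 | 75.8 |
| alder | 12.0 | 3.9 | 1.2 | 1.2 | 55.8 |
| alder | 25.0 | 8.3 | 3.4 | 1.8 | 36.2 |
| alder | 40.0 | 8.4 | 6.5 | 1.4 | 24.4 |
| larch | 3.00 | 2.8 | 0 | 3.4 | 81.8 |
| larch | 6.00 | 4.5 | 0 | 3.3 | 71.4 |
| larch | 15.0 | 10.0 | 2.6 | 1.6 | 47.0 |
| larch | 40.0 | 14.6 | 12.8 | 1.1 | 19.6 |

(each reading ± 1 percentage point)

- reactions considered so far: L + X -> J; J <-> D; D <-> X + Z; L <-> G; Z -> E
- a reading of L is of its free form alone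

- which of these there is most of at the end, counted by the L in it, winter (Z / E / L / J)
- which of these there is most of at the end, counted by the L in it, dusk (Z / E / L / J)
- which of these there is most of at the end, counted by the L in it, noon (Z / E / L / J)
- final amount of the leader among these, as a percentage of the L charged, in winter
- final amount of the leader among these, as a percentage of the L charged, in dusk
- final amount of the leader among these, as a percentage of the L charged, in noon

What feeds E? In the scheme considered, the step written to E is Z → E, so I take [E] to climb at [Z]/τ.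

Read τ. Larch gained 10 percentage points of E between its last two readings, more than cedar or alder between theirs, so I use larch. Elapsed time times mean [Z], over that gain, gives τ = 30.1 h, the mean life of Z before it turns into E. It is a reading and carries the scatter.

What is [Z] at 2 mol% of X? Cedar and alder read 7.8 % and 8.4 % at 40.0 h, though their L charges are 23 mM and 52 mM. I take the mean, 8.10 %, as a plateau (a quasi-steady state).

And [E] in dusk? The large term is the flow after 40.0 h, which is [Z]/τ times the time left to 5.0 d, or 21.5 %. The correction is the E that cedar and alder already read at 40.0 h, with mean 6.75 %. Together they give 28.2 %.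

Where is this weak? The latest reading stands at 40.0 h, so a flat [Z] beyond it is my assumption.

The forecast differs from my figure for E in dusk. It names L at 19.5 % in winter, E at 27.5 % in dusk and E at 55 % in noon, and it says: “Z→E has k about 0.03/h, so Z plateaus near 9%.”

The flasks give L at 18.9 % in winter, E at 25.7 % in dusk and E at 50.8 % in noon.

    L + X → J (k = 0.750 M⁻¹ min⁻¹)
    J ⇌ D (K = 0.550, k = 0.340 min⁻¹)
    D ⇌ X + Z (K = 0.0680 M, k = 0.0120 min⁻¹)
    L ⇌ G (K = 2.90, k = 7.30 × 10⁻⁴ min⁻¹)
    Z → E (k = 4.70 × 10⁻⁴ min⁻¹)

Dusk ends with [Z] at 8.36 %. Taking the correction in proportion to [Z], τ turns that into 29.2 % of E, and dusk holds less, 25.7 %. The neighbouring flask is dusk with 1.2 mol% of X. Its [Z] is 5.63 %, so the same reckoning gives 19.7 % of E, and that flask holds less, 16.4 %. Dusk's leader, E, stands in the neighbouring flask behind L, at 16.4 % against 17.9 %.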